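**Strategy.** The route rests on disconnecting ring B (C4a–C5–C6–C7–C8–C8a) across C4a–C5 and C8–C8a: its trans carbon substituents at C4a and C8a and its C7 methyl, para to C4a, are the imprint of isoprene on an (E)-fumarate. An N-fumaroyl (S)-4-benzyloxazolidinone carrying a tert-butyl ester therefore adds isoprene under Et2AlCl, closing ring B and setting C4a and C8a in one operation while leaving C4 and C1 as two distinguishable carboxyl carbons. Amide-directed hydrogenation then sets C7; ring A follows by aldol addition and ring-closing metathesis, the propenyl group enters through an enol triflate, and a lithiated dimethoxypyridine supplies the acylpyridone.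

Key step: step 2

Remarks on the chemistry:
- Locants C1 to C8a are those of the hexahydronaphthalene core of the target (C1 propenyl, C2 acyl, C4 and C7 methyl; ring A = C1–C4, C4a, C8a; ring B = C4a–C8a).
- Assumption: mono-tert-butyl fumarate, 5-bromo-2,4-dimethoxypyridine, [4-(methoxymethoxy)phenyl]boronic acid and (E)-prop-1-enylboronic acid are purchased.
- The dienophile carries a tert-butyl ester: it is a poor ligand for aluminium and iridium, inert to MeMgBr, and leaves the imide as the only group attacked by hydroperoxide.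
- The (S)-auxiliary shields the C(alpha)-re face, so the adduct is the (1S,6S)-isomer, which corresponds to 8aS and 4aS of the target.

**Route**

Step 1
Reactants: 1 mono-tert-butyl fumarate; 2 (S)-4-benzyl-1,3-oxazolidin-2-one
Product: 4 tert-butyl (E)-4-[(4S)-4-benzyl-2-oxo-1,3-oxazolidin-3-yl]-4-oxobut-2-enoate, via pivalic mixed anhydride 3 (not isolated)
Conditions: PivCl, Et3N, THF, −20 °C; then 2, LiCl, −20 °C to rt
Reagents that add atoms: none
Why: N-acylation of the oxazolidinone by a mixed pivalic anhydride under LiCl/Et3N activation takes place at the unhindered fumaroyl carbonyl under conditions that neither isomerise the (E)-alkene nor touch the acid-labile tert-butyl ester; no stereocentre is formed.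

Step 2
Reactants: 4 tert-butyl (E)-4-[(4S)-4-benzyl-2-oxo-1,3-oxazolidin-3-yl]-4-oxobut-2-enoate; 5 isoprene
Product: 6 tert-butyl (1S,6S)-6-[(4S)-4-benzyl-2-oxo-1,3-oxazolidine-3-carbonyl]-3-methylcyclohex-3-ene-1-carboxylate
Conditions: Et2AlCl (1.5 equiv), isoprene (5 equiv), CH2Cl2, −78 °C; then 1 M HCl
Reagents that add atoms: none
Why: Et2AlCl forms a cationic aluminium chelate of the two imide carbonyls, which holds the fumaroyl unit s-cis and coplanar, and isoprene adds in a concerted, asynchronous [4+2] cycloaddition. The closest known reaction type is the Lewis-acid-promoted, auxiliary-controlled Diels–Alder reaction of N-enoyl oxazolidinones with acyclic dienes. Ring B closes as the cycloadduct ring in an intermolecular cycloaddition in which C4a–C5 and C8–C8a are formed together, suprafacially on both partners. C4a (locant 6 of 6, S) is controlled by the benzyl group of the auxiliary, which shields the C(alpha)-re face so that the diene adds to the si face; C8a (locant 1, S) follows from the (E)-geometry of the dienophile, which is transferred stereospecifically and places the two carboxyl carbons trans. The step needs facial selectivity, secured by the chelated s-cis imide, and para regioselectivity, secured because the cationic imide chelate polarises the double bond far more than the tert-butyl ester, so that the ester-bearing carbon bonds to C1 of isoprene and the methyl group ends at C7.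

Step 3
Reactants: 6 tert-butyl (1S,6S)-6-[(4S)-4-benzyl-2-oxo-1,3-oxazolidine-3-carbonyl]-3-methylcyclohex-3-ene-1-carboxylate
Product: 8 (1S,6S)-6-(tert-butoxycarbonyl)-4-methylcyclohex-3-ene-1-carboxylic acid, via peroxy acid 7 (not isolated)
Conditions: LiOH, H2O2, THF/H2O, 0 °C; then aq Na2SO3; then HCl (pH 3)
Reagents that add atoms: hydrogen peroxide, OO
Why: Hydroperoxide cleavage of the N-acyl oxazolidinone attacks the exocyclic imide carbonyl selectively and the peracid anion is reduced by sulfite before acidification, so the tert-butyl ester, the trisubstituted alkene and both stereocentres are untouched and the auxiliary is recovered.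

Step 4
Reactants: 8 (1S,6S)-6-(tert-butoxycarbonyl)-4-methylcyclohex-3-ene-1-carboxylic acid
Product: 10 tert-butyl (1S,6S)-6-[methoxy(methyl)carbamoyl]-3-methylcyclohex-3-ene-1-carboxylate, via acyl imidazole 9 (not isolated)
Conditions: CDI, CH2Cl2, rt; then MeNH(OMe)·HCl, rt
Reagents that add atoms: N,O-dimethylhydroxylamine hydrochloride, CNOC.Cl
Why: Amide coupling through the acyl imidazole is neutral and mild, so C4a does not epimerise, and it installs a Weinreb amide that serves first as the directing group and then as the ketone precursor.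

Step 5
Reactants: 10 tert-butyl (1S,6S)-6-[methoxy(methyl)carbamoyl]-3-methylcyclohex-3-ene-1-carboxylate
Product: 11 tert-butyl (1S,2S,5S)-2-[methoxy(methyl)carbamoyl]-5-methylcyclohexane-1-carboxylate
Conditions: [Ir(cod)(PCy3)(py)]PF6 (5 mol %), H2 (1 atm), CH2Cl2, 0 °C to rt
Reagents that add atoms: none
Why: Amide-directed homogeneous hydrogenation: the Lewis-basic tertiary amide oxygen should bind the cationic iridium centre much more strongly than the hindered tert-butyl ester, so both hydrogen atoms are delivered to the face of C6=C7 that carries the C4a carbonyl group, which sets C7 (7S) with the methyl trans to C4 and cis to C1, all three substituents equatorial.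

Step 6
Reactants: 11 tert-butyl (1S,2S,5S)-2-[methoxy(methyl)carbamoyl]-5-methylcyclohexane-1-carboxylate
Product: 13 tert-butyl (1S,2S,5S)-2-acetyl-5-methylcyclohexane-1-carboxylate, via magnesium hemiaminal chelate 12 (not isolated)
Conditions: MeMgBr, THF, −78 to 0 °C; aq NH4Cl
Reagents that add atoms: methylmagnesium bromide, C[Mg]Br
Why: Weinreb ketone synthesis: the five-membered magnesium chelate resists a second addition and collapses to the methyl ketone only on work-up, while the tert-butyl ester is inert to MeMgBr at this temperature and the trans-diequatorial C4a centre is the thermodynamic one.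

Step 7
Reactants: 13 tert-butyl (1S,2S,5S)-2-acetyl-5-methylcyclohexane-1-carboxylate
Product: 14 tert-butyl (1S,2S,5S)-5-methyl-2-(prop-1-en-2-yl)cyclohexane-1-carboxylate
Conditions: Ph3PCH3Br, KOtBu, THF, 0 °C to rt
Reagents that add atoms: methyltriphenylphosphonium bromide, C[P+](c1ccccc1)(c1ccccc1)c1ccccc1.[Br-]
Why: Wittig methylenation of an unhindered methyl ketone turns C4 into the isopropenyl carbon needed for ring closure; the tert-butyl ester does not react and C4a, already the more stable epimer, is not at risk.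

Step 8
Reactants: 14 tert-butyl (1S,2S,5S)-5-methyl-2-(prop-1-en-2-yl)cyclohexane-1-carboxylate
Product: 15 [(1S,2S,5S)-5-methyl-2-(prop-1-en-2-yl)cyclohexyl]methanol
Conditions: LiAlH4, THF, 0 °C to rt
Reagents that add atoms: none
Why: Hydride reduction of the ester with LiAlH4 gives the primary alcohol at C1 without affecting the 1,1-disubstituted alkene or any stereocentre.

Step 9
Reactants: 15 [(1S,2S,5S)-5-methyl-2-(prop-1-en-2-yl)cyclohexyl]methanol
Product: 16 (1S,2S,5S)-5-methyl-2-(prop-1-en-2-yl)cyclohexane-1-carbaldehyde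
Conditions: Dess–Martin periodinane (DMP), pyridine, CH2Cl2, 0 °C to rt
Reagents that add atoms: none
Why: Dess–Martin oxidation under buffered conditions stops at the aldehyde and avoids both epimerisation at C8a (already the trans, thermodynamic arrangement) and acid-induced carbonyl-ene cyclisation onto the isopropenyl group.

Step 10
Reactants: 16 (1S,2S,5S)-5-methyl-2-(prop-1-en-2-yl)cyclohexane-1-carbaldehyde; 17 methyl but-3-enoate
Product: 19 methyl 2-{hydroxy[(1S,2S,5S)-5-methyl-2-(prop-1-en-2-yl)cyclohexyl]methyl}but-3-enoate (mixture of epimers at the two new centres), via lithium dienolate 18 (not isolated)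
Conditions: 17, LiN(i-Pr)2, THF, −78 °C; then 16, −78 °C; aq NH4Cl
Reagents that add atoms: none
Why: Kinetic aldol addition of the lithium dienolate of a but-3-enoate occurs at its alpha carbon (deconjugative aldol), joining C1 to C2, which then carries the ester carbon and the vinyl group (C3); the new centres at C1 and C2 need no control because both become sp2 in steps 12 and 13.

Step 11
Reactants: 19 methyl 2-{hydroxy[(1S,2S,5S)-5-methyl-2-(prop-1-en-2-yl)cyclohexyl]methyl}but-3-enoate
Product: 20 methyl (4aS,7S,8aS)-1-hydroxy-4,7-dimethyl-1,2,4a,5,6,7,8,8a-octahydronaphthalene-2-carboxylate (epimers at C1 and C2)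
Conditions: second-generation Grubbs catalyst RuCl2(=CHPh)(H2IMes)(PCy3) (5 mol %), CH2Cl2, 40 °C
Reagents that add atoms: none
Why: Ring-closing metathesis starts at the monosubstituted vinyl group and closes onto the isopropenyl group, forming the trisubstituted C3=C4 bond of ring A with loss of ethylene; the two arms are trans-diequatorial on ring B, so a strain-free trans-fused six-membered ring results and no stereocentre is touched.

Step 12
Reactants: 20 methyl (4aS,7S,8aS)-1-hydroxy-4,7-dimethyl-1,2,4a,5,6,7,8,8a-octahydronaphthalene-2-carboxylate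
Product: 21 methyl (4aS,7S,8aS)-4,7-dimethyl-1-oxo-1,2,4a,5,6,7,8,8a-octahydronaphthalene-2-carboxylate (keto and enol forms)
Conditions: DMP, pyridine, CH2Cl2, 0 °C to rt
Reagents that add atoms: none
Why: Dess–Martin oxidation of the secondary alcohol gives the beta-keto ester, in which the epimers at C1 and C2 converge, while C8a, now alpha to the ketone, stays in the favoured trans-fused arrangement.

Step 13
Reactants: 21 methyl (4aS,7S,8aS)-4,7-dimethyl-1-oxo-1,2,4a,5,6,7,8,8a-octahydronaphthalene-2-carboxylate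
Product: 22 methyl (4aS,7S,8aS)-4,7-dimethyl-1-(trifluoromethanesulfonyloxy)-4a,5,6,7,8,8a-hexahydronaphthalene-2-carboxylate
Conditions: Tf2O, i-Pr2NEt, CH2Cl2, −78 °C
Reagents that add atoms: trifluoromethanesulfonic anhydride, O=S(=O)(OS(=O)(=O)C(F)(F)F)C(F)(F)F
Why: O-Sulfonylation of the beta-keto ester enol with Tf2O and a hindered amine gives the enol triflate regiospecifically, because only the enol between the two carbonyl groups is populated, and thereby fixes the C1=C2 bond next to C3=C4.

Step 14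
Reactants: 22 methyl (4aS,7S,8aS)-4,7-dimethyl-1-(trifluoromethanesulfonyloxy)-4a,5,6,7,8,8a-hexahydronaphthalene-2-carboxylate; 23 (E)-prop-1-enylboronic acid
Product: 24 methyl (4aS,7S,8aS)-4,7-dimethyl-1-[(E)-prop-1-enyl]-4a,5,6,7,8,8a-hexahydronaphthalene-2-carboxylate
Conditions: Pd(PPh3)4 (5 mol %), K3PO4, 1,4-dioxane/H2O, 60 °C
Reagents that add atoms: none
Why: Suzuki–Miyaura coupling of the electron-poor enol triflate with the (E)-alkenylboronic acid proceeds with retention of alkene geometry and installs the propenyl group at C1 under a mild base that should not deprotonate C8a.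

Step 15
Reactants: 24 methyl (4aS,7S,8aS)-4,7-dimethyl-1-[(E)-prop-1-enyl]-4a,5,6,7,8,8a-hexahydronaphthalene-2-carboxylate
Product: 25 {(4aS,7S,8aS)-4,7-dimethyl-1-[(E)-prop-1-enyl]-4a,5,6,7,8,8a-hexahydronaphthalen-2-yl}methanol
Conditions: i-Bu2AlH, CH2Cl2, −78 °C
Reagents that add atoms: none
Why: 1,2-Reduction of the conjugated ester with i-Bu2AlH at low temperature gives the allylic alcohol without touching the triene.

Step 16
Reactants: 25 {(4aS,7S,8aS)-4,7-dimethyl-1-[(E)-prop-1-enyl]-4a,5,6,7,8,8a-hexahydronaphthalen-2-yl}methanol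
Product: 26 (4aS,7S,8aS)-4,7-dimethyl-1-[(E)-prop-1-enyl]-4a,5,6,7,8,8a-hexahydronaphthalene-2-carbaldehyde
Conditions: MnO2, CH2Cl2, rt
Reagents that add atoms: none
Why: MnO2 oxidises allylic alcohols selectively under neutral conditions, giving the dienal without isomerisation of the triene.

Step 17
Reactants: 27 5-bromo-2,4-dimethoxypyridine; 28 [4-(methoxymethoxy)phenyl]boronic acid
Product: 29 2,4-dimethoxy-5-[4-(methoxymethoxy)phenyl]pyridine
Conditions: Pd(PPh3)4 (3 mol %), K2CO3, 1,4-dioxane/H2O, 90 °C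
Reagents that add atoms: none
Why: Suzuki–Miyaura coupling of the 5-bromopyridine with the arylboronic acid forms the biaryl bond, and the methyl and methoxymethyl ethers are stable to aqueous carbonate.

Step 18
Reactants: 29 2,4-dimethoxy-5-[4-(methoxymethoxy)phenyl]pyridine; 26 (4aS,7S,8aS)-4,7-dimethyl-1-[(E)-prop-1-enyl]-4a,5,6,7,8,8a-hexahydronaphthalene-2-carbaldehyde
Product: 31 {(4aS,7S,8aS)-4,7-dimethyl-1-[(E)-prop-1-enyl]-4a,5,6,7,8,8a-hexahydronaphthalen-2-yl}{2,4-dimethoxy-5-[4-(methoxymethoxy)phenyl]pyridin-3-yl}methanol (both carbinol epimers), via 3-lithiopyridine 30 (not isolated)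
Conditions: 29, n-BuLi, THF, −78 to −40 °C; then 26, −78 °C; aq NH4Cl
Reagents that add atoms: none
Why: Directed ortho-metalation removes the pyridine C3 proton, the only one flanked by two methoxy groups and therefore the most acidic, and the aryllithium adds 1,2 to the aldehyde; the carbinol centre is formed without control because it is oxidised in step 19.

Step 19
Reactants: 31 {(4aS,7S,8aS)-4,7-dimethyl-1-[(E)-prop-1-enyl]-4a,5,6,7,8,8a-hexahydronaphthalen-2-yl}{2,4-dimethoxy-5-[4-(methoxymethoxy)phenyl]pyridin-3-yl}methanol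
Product: 32 {(4aS,7S,8aS)-4,7-dimethyl-1-[(E)-prop-1-enyl]-4a,5,6,7,8,8a-hexahydronaphthalen-2-yl}{2,4-dimethoxy-5-[4-(methoxymethoxy)phenyl]pyridin-3-yl}methanone
Conditions: DMP, pyridine, CH2Cl2, 0 °C to rt
Reagents that add atoms: none
Why: Dess–Martin oxidation of the doubly activated (allylic and pyridylic) secondary alcohol gives the ketone under buffered conditions that leave the triene and the acetal intact.

Step 20
Reactants: 32 {(4aS,7S,8aS)-4,7-dimethyl-1-[(E)-prop-1-enyl]-4a,5,6,7,8,8a-hexahydronaphthalen-2-yl}{2,4-dimethoxy-5-[4-(methoxymethoxy)phenyl]pyridin-3-yl}methanone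
Product: 33 ilicicolin J, 3-{(4aS,7S,8aS)-4,7-dimethyl-1-[(E)-prop-1-enyl]-4a,5,6,7,8,8a-hexahydronaphthalene-2-carbonyl}-4-hydroxy-5-(4-hydroxyphenyl)pyridin-2(1H)-one
Conditions: BBr3, CH2Cl2, −78 to 0 °C; then H2O
Reagents that add atoms: none
Why: Boron tribromide ether cleavage: both pyridine methoxy groups flank the ketone and should be cleaved at low temperature with chelation assistance (the 2-methoxy group giving the pyridone), the methoxymethyl acetal is the most labile ether present, and the triene is deactivated toward electrophiles by the boron-bound ketone.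

**Compound list**

1 | mono-tert-butyl fumarate, (E)-4-tert-butoxy-4-oxobut-2-enoic acid | CC(C)(C)OC(=O)/C=C/C(=O)O | starting material
2 | (S)-4-benzyl-1,3-oxazolidin-2-one | O=C1N[C@@H](Cc2ccccc2)CO1 | starting material
3 | mixed anhydride of 1 with pivalic acid | CC(C)(C)OC(=O)/C=C/C(=O)OC(=O)C(C)(C)C | intermediate (not isolated)
4 | tert-butyl (E)-4-[(4S)-4-benzyl-2-oxo-1,3-oxazolidin-3-yl]-4-oxobut-2-enoate | CC(C)(C)OC(=O)/C=C/C(=O)N1[C@@H](Cc2ccccc2)COC1=O | intermediate
5 | isoprene | C=CC(C)=C | starting material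
6 | tert-butyl (1S,6S)-6-[(4S)-4-benzyl-2-oxo-1,3-oxazolidine-3-carbonyl]-3-methylcyclohex-3-ene-1-carboxylate | O=C(N1[C@@H](Cc2ccccc2)COC1=O)[C@H]3CC=C(C)C[C@@H]3C(=O)OC(C)(C)C | intermediate
7 | (1S,6S)-6-(tert-butoxycarbonyl)-4-methylcyclohex-3-ene-1-carboperoxoic acid | OOC(=O)[C@H]1CC=C(C)C[C@@H]1C(=O)OC(C)(C)C | intermediate (not isolated)
8 | (1S,6S)-6-(tert-butoxycarbonyl)-4-methylcyclohex-3-ene-1-carboxylic acid | OC(=O)[C@H]1CC=C(C)C[C@@H]1C(=O)OC(C)(C)C | intermediate
9 | tert-butyl (1S,6S)-6-(imidazole-1-carbonyl)-3-methylcyclohex-3-ene-1-carboxylate | O=C(n1ccnc1)[C@H]2CC=C(C)C[C@@H]2C(=O)OC(C)(C)C | intermediate (not isolated)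
10 | tert-butyl (1S,6S)-6-[methoxy(methyl)carbamoyl]-3-methylcyclohex-3-ene-1-carboxylate | CON(C)C(=O)[C@H]1CC=C(C)C[C@@H]1C(=O)OC(C)(C)C | intermediate
11 | tert-butyl (1S,2S,5S)-2-[methoxy(methyl)carbamoyl]-5-methylcyclohexane-1-carboxylate | CON(C)C(=O)[C@H]1CC[C@H](C)C[C@@H]1C(=O)OC(C)(C)C | intermediate
12 | bromomagnesium salt of the hemiaminal from 11 and MeMgBr (carbinol carbon unassigned) | CON(C)C(C)(O[Mg]Br)[C@H]1CC[C@H](C)C[C@@H]1C(=O)OC(C)(C)C | intermediate (not isolated)
13 | tert-butyl (1S,2S,5S)-2-acetyl-5-methylcyclohexane-1-carboxylate | CC(=O)[C@H]1CC[C@H](C)C[C@@H]1C(=O)OC(C)(C)C | intermediate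
14 | tert-butyl (1S,2S,5S)-5-methyl-2-(prop-1-en-2-yl)cyclohexane-1-carboxylate | C=C(C)[C@H]1CC[C@H](C)C[C@@H]1C(=O)OC(C)(C)C | intermediate
15 | [(1S,2S,5S)-5-methyl-2-(prop-1-en-2-yl)cyclohexyl]methanol | C=C(C)[C@H]1CC[C@H](C)C[C@@H]1CO | intermediate
16 | (1S,2S,5S)-5-methyl-2-(prop-1-en-2-yl)cyclohexane-1-carbaldehyde | C=C(C)[C@H]1CC[C@H](C)C[C@@H]1C=O | intermediate
17 | methyl but-3-enoate | C=CCC(=O)OC | starting material
18 | lithium 1-methoxybuta-1,3-dien-1-olate | [Li]OC(OC)=CC=C | intermediate (not isolated)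
19 | methyl 2-{hydroxy[(1S,2S,5S)-5-methyl-2-(prop-1-en-2-yl)cyclohexyl]methyl}but-3-enoate (epimers at the carbinol and alpha carbons) | C=C(C)[C@H]1CC[C@H](C)C[C@@H]1C(O)C(C=C)C(=O)OC | intermediate
20 | methyl (4aS,7S,8aS)-1-hydroxy-4,7-dimethyl-1,2,4a,5,6,7,8,8a-octahydronaphthalene-2-carboxylate (epimers at C1, C2) | COC(=O)C1C=C(C)[C@H]2CC[C@H](C)C[C@@H]2C1O | intermediate
21 | methyl (4aS,7S,8aS)-4,7-dimethyl-1-oxo-1,2,4a,5,6,7,8,8a-octahydronaphthalene-2-carboxylate | COC(=O)C1C=C(C)[C@H]2CC[C@H](C)C[C@@H]2C1=O | intermediate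
22 | methyl (4aS,7S,8aS)-4,7-dimethyl-1-(trifluoromethanesulfonyloxy)-4a,5,6,7,8,8a-hexahydronaphthalene-2-carboxylate | FC(F)(F)S(=O)(=O)OC1=C(C(=O)OC)C=C(C)[C@H]2CC[C@H](C)C[C@H]12 | intermediate
23 | (E)-prop-1-enylboronic acid | C/C=C/B(O)O | starting material
24 | methyl (4aS,7S,8aS)-4,7-dimethyl-1-[(E)-prop-1-enyl]-4a,5,6,7,8,8a-hexahydronaphthalene-2-carboxylate | C/C=C/C1=C(C(=O)OC)C=C(C)[C@H]2CC[C@H](C)C[C@H]12 | intermediate
25 | {(4aS,7S,8aS)-4,7-dimethyl-1-[(E)-prop-1-enyl]-4a,5,6,7,8,8a-hexahydronaphthalen-2-yl}methanol | C/C=C/C1=C(CO)C=C(C)[C@H]2CC[C@H](C)C[C@H]12 | intermediate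
26 | (4aS,7S,8aS)-4,7-dimethyl-1-[(E)-prop-1-enyl]-4a,5,6,7,8,8a-hexahydronaphthalene-2-carbaldehyde | C/C=C/C1=C(C=O)C=C(C)[C@H]2CC[C@H](C)C[C@H]12 | intermediate
27 | 5-bromo-2,4-dimethoxypyridine | COc1cc(OC)c(Br)cn1 | starting material
28 | [4-(methoxymethoxy)phenyl]boronic acid | COCOc1ccc(B(O)O)cc1 | starting material
29 | 2,4-dimethoxy-5-[4-(methoxymethoxy)phenyl]pyridine | COCOc1ccc(-c2cnc(OC)cc2OC)cc1 | intermediate
30 | {2,4-dimethoxy-5-[4-(methoxymethoxy)phenyl]pyridin-3-yl}lithium | [Li]c1c(OC)ncc(-c2ccc(OCOC)cc2)c1OC | intermediate (not isolated)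
31 | {(4aS,7S,8aS)-4,7-dimethyl-1-[(E)-prop-1-enyl]-4a,5,6,7,8,8a-hexahydronaphthalen-2-yl}{2,4-dimethoxy-5-[4-(methoxymethoxy)phenyl]pyridin-3-yl}methanol (carbinol epimers) | C/C=C/C1=C(C(O)c3c(OC)ncc(-c4ccc(OCOC)cc4)c3OC)C=C(C)[C@H]2CC[C@H](C)C[C@H]12 | intermediate
32 | {(4aS,7S,8aS)-4,7-dimethyl-1-[(E)-prop-1-enyl]-4a,5,6,7,8,8a-hexahydronaphthalen-2-yl}{2,4-dimethoxy-5-[4-(methoxymethoxy)phenyl]pyridin-3-yl}methanone | C/C=C/C1=C(C(=O)c3c(OC)ncc(-c4ccc(OCOC)cc4)c3OC)C=C(C)[C@H]2CC[C@H](C)C[C@H]12 | intermediate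
33 | ilicicolin J, 3-{(4aS,7S,8aS)-4,7-dimethyl-1-[(E)-prop-1-enyl]-4a,5,6,7,8,8a-hexahydronaphthalene-2-carbonyl}-4-hydroxy-5-(4-hydroxyphenyl)pyridin-2(1H)-one | C/C=C/C1=C(C(=O)c2c(O)c(-c3ccc(O)cc3)c[nH]c2=O)C=C(C)[C@H]2CC[C@H](C)C[C@H]12 | target

**Totals**

Total step count: 20. Longest linear sequence: 19 steps (steps 1 to 16 and 18 to 20); step 17 prepares the pyridine fragment.

**Steps most likely to fail**

1. Step 2. The aluminium reagent may be partly engaged by the ester carbonyl, so that the imide is not held as the two-point chelate; this would lower both facial and para selectivity, and the Lewis acid may also strip the tert-butyl group. The fallback replaces auxiliary control by catalyst control; it sets out from 1 and returns at 8. Mixed anhydride 3 is made from 1 as in step 1 and treated with oxazolidin-2-one, LiCl and Et3N to give tert-butyl (E)-4-oxo-4-(2-oxo-1,3-oxazolidin-3-yl)but-2-enoate F1. With isoprene and [Cu((R,R)-t-Bu-box)](SbF6)2 (10 mol %) in CH2Cl2, a catalyst that activates only through two-point binding of the imide and is too mild to cleave the ester, F1 should give tert-butyl (1S,6S)-3-methyl-6-(2-oxo-1,3-oxazolidine-3-carbonyl)cyclohex-3-ene-1-carboxylate F2; the (R,R)-ligand is expected to expose the same C(alpha)-si face. LiOH/H2O2 then leads through peroxy acid 7 to acid 8.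

2. Step 5. Hydrogen may be delivered from the ester-bearing face, by ester-bound or unbound catalyst, which would give the C7 epimer with an axial methyl group. The fallback replaces directed delivery by thermodynamic control through hydrogen-atom transfer; it sets out from 10 and returns at 11. With Mn(dpm)3 (cat.), PhSiH3 and t-BuOOH in i-PrOH at rt, the alkene takes up a hydrogen atom at C6, and the tertiary C7 radical is reduced from the axial direction of a ring held by the two trans-diequatorial carbonyl groups, so the methyl group should end equatorial as in 11. No new compound is made.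

3. Step 20. Bromide or hydrogen bromide may add to the cross-conjugated triene, the Lewis acid may shift double bonds, or the 2-methoxy group may be cleaved incompletely. The fallback uses fluoride-labile protection throughout; it sets out from 26 and returns at 33. 5-Bromo-2,4-dichloropyridine and 2-(trimethylsilyl)ethanol with NaH in DMF (0 to 70 °C) should give, by double nucleophilic aromatic substitution, 5-bromo-2,4-bis[2-(trimethylsilyl)ethoxy]pyridine F3. Suzuki–Miyaura coupling with {4-[(tert-butyldimethylsilyl)oxy]phenyl}boronic acid (Pd(PPh3)4, K2CO3) gives 5-{4-[(tert-butyldimethylsilyl)oxy]phenyl}-2,4-bis[2-(trimethylsilyl)ethoxy]pyridine F4. Lithiation with n-BuLi at −78 °C gives the 3-lithio derivative of F4, (5-{4-[(tert-butyldimethylsilyl)oxy]phenyl}-2,4-bis[2-(trimethylsilyl)ethoxy]pyridin-3-yl)lithium F5, which adds to 26 to give the carbinol (5-{4-[(tert-butyldimethylsilyl)oxy]phenyl}-2,4-bis[2-(trimethylsilyl)ethoxy]pyridin-3-yl){(4aS,7S,8aS)-4,7-dimethyl-1-[(E)-prop-1-enyl]-4a,5,6,7,8,8a-hexahydronaphthalen-2-yl}methanol F6. Dess–Martin oxidation gives the corresponding ketone, (5-{4-[(tert-butyldimethylsilyl)oxy]phenyl}-2,4-bis[2-(trimethylsilyl)ethoxy]pyridin-3-yl){(4aS,7S,8aS)-4,7-dimethyl-1-[(E)-prop-1-enyl]-4a,5,6,7,8,8a-hexahydronaphthalen-2-yl}methanone F7. Bu4NF in THF then removes all three silicon-based groups under non-acidic conditions to give 33.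

**Further compounds**

F1 | step 2 | tert-butyl (E)-4-oxo-4-(2-oxo-1,3-oxazolidin-3-yl)but-2-enoate | CC(C)(C)OC(=O)/C=C/C(=O)N1CCOC1=O
F2 | step 2 | tert-butyl (1S,6S)-3-methyl-6-(2-oxo-1,3-oxazolidine-3-carbonyl)cyclohex-3-ene-1-carboxylate | O=C(N1CCOC1=O)[C@H]2CC=C(C)C[C@@H]2C(=O)OC(C)(C)C
F0 | step 5 | none | none
F3 | step 20 | 5-bromo-2,4-bis[2-(trimethylsilyl)ethoxy]pyridine | C[Si](C)(C)CCOc1cc(OCC[Si](C)(C)C)c(Br)cn1
F4 | step 20 | 5-{4-[(tert-butyldimethylsilyl)oxy]phenyl}-2,4-bis[2-(trimethylsilyl)ethoxy]pyridine | C[Si](C)(C)CCOc1cc(OCC[Si](C)(C)C)c(-c2ccc(O[Si](C)(C)C(C)(C)C)cc2)cn1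
F5 | step 20 | (5-{4-[(tert-butyldimethylsilyl)oxy]phenyl}-2,4-bis[2-(trimethylsilyl)ethoxy]pyridin-3-yl)lithium | [Li]c1c(OCC[Si](C)(C)C)ncc(-c2ccc(O[Si](C)(C)C(C)(C)C)cc2)c1OCC[Si](C)(C)C
F6 | step 20 | (5-{4-[(tert-butyldimethylsilyl)oxy]phenyl}-2,4-bis[2-(trimethylsilyl)ethoxy]pyridin-3-yl){(4aS,7S,8aS)-4,7-dimethyl-1-[(E)-prop-1-enyl]-4a,5,6,7,8,8a-hexahydronaphthalen-2-yl}methanol | C/C=C/C1=C(C(O)c3c(OCC[Si](C)(C)C)ncc(-c4ccc(O[Si](C)(C)C(C)(C)C)cc4)c3OCC[Si](C)(C)C)C=C(C)[C@H]2CC[C@H](C)C[C@H]12
F7 | step 20 | (5-{4-[(tert-butyldimethylsilyl)oxy]phenyl}-2,4-bis[2-(trimethylsilyl)ethoxy]pyridin-3-yl){(4aS,7S,8aS)-4,7-dimethyl-1-[(E)-prop-1-enyl]-4a,5,6,7,8,8a-hexahydronaphthalen-2-yl}methanone | C/C=C/C1=C(C(=O)c3c(OCC[Si](C)(C)C)ncc(-c4ccc(O[Si](C)(C)C(C)(C)C)cc4)c3OCC[Si](C)(C)C)C=C(C)[C@H]2CC[C@H](C)C[C@H]12
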